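(The numbers in the tables come from a simulation from invented constants.)

A colleague at the bench charged Tuesday's flask with substrate, activator and capture agent, followed it to 15.0 min, and asks what stands at 30 min; Wednesday's run had less capture agent.

| setting | Tuesday's | Wednesday's | flask |
|---|---|---|---|
| substrate | 0.050 M | 0.050 M | 0.050 M |
| activator | 0.050 M | 0.050 M | 0.0500 M |
| capture agent | 0.050 M | 0.034 M | 0.0500 M |
| remark | the very flask that is asked about, followed so far | run made earlier |  |
| time |  |  | 30 min |

| run | time / min | trapped intermediate / % | substrate / % | side product / % | over-reaction product / % | ring / % | open dimer / % |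
|---|---|---|---|---|---|---|---|
| Tuesday's | 1.33 | 2.4 | 87.3 | 0.1 | 0 | 0.8 | 4.8 |
| Tuesday's | 3.00 | 6.7 | 74.1 | 1.0 | 0.2 | 3.2 | 10.7 |
| Tuesday's | 6.00 | 11.0 | 57.6 | 0.7 | 0.2 | 8.6 | 19.3 |
| Tuesday's | 15.0 | 20.8 | 34.4 | 1.6 | 1.0 | 14.9 | 28.4 |
| Wednesday's | 1.50 | 1.9 | 86.4 | 0.4 | 0.7 | 1.8 | 5.1 |
| Wednesday's | 4.00 | 5.8 | 66.7 | 1.4 | 0 | 6.6 | 16.1 |
| Wednesday's | 8.00 | 10.8 | 49.1 | 2.1 | 0 | 11.6 | 25.5 |
| Wednesday's | 12.0 | 14.3 | 37.8 | 1.8 | 1.0 | 14.3 | 28.7 |

(each reading ± 0.5 percentage points)

- the species that holds most of what was charged as substrate, at 30 min (ring / open dimer / substrate / trapped intermediate / over-reaction product / side product)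
- the largest share itself, whichever of these holds it, in percent of the substrate charged

- a species is counted by the substrate in it: one open dimer counts as two

We read Tuesday's flask as a ladder of times. On the fastest rung, its balance at 1.33 min reads short by 4.6 percentage points; set against the early loss of substrate, that reading gives an unseen activated form a rough lifetime of 0.482 min. Next comes substrate: a second-order line through its 15.0 min reading gives a time scale τ of 7.87 min, hence 20.8% left at 30 min. Over-reaction product stands at 1.0% at 15.0 min, against a scatter of 0.5 points, so we leave it out.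

Since that lifetime is far shorter than τ, we treat the activated form as dividing at each moment among its exits, and we compare the two that lead to open dimer and trapped intermediate. Tuesday's readings from 6.00 min to 15.0 min give 1.70 for the selectivity factor σ, the open dimer gained per point of trapped intermediate, divided by the mean ratio of substrate to capture agent. Wednesday's readings from 4.00 min to 12.0 min give 1.64, despite their different capture agent charge. Keeping Tuesday's trapped gain per substrate lost, we reckon 26.6% trapped intermediate at 30 min. The mean split is then 0.614, so open dimer reaches 31.9% and stays ahead.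

The forecast differs: it names trapped intermediate, puts the largest share at 30%, range 27% to 34%, and says “Trapped intermediate narrowly leads open dimer”.

Tuesday's flask gives open dimer at 32.5%, with trapped intermediate at 26.2%.

    substrate + activator → activated form (k = 0.0292 L mol⁻¹ s⁻¹)
    activated form → ring (k = 0.00624 s⁻¹)
    substrate + activated form → open dimer (k = 0.191 L mol⁻¹ s⁻¹)
    activated form → side product (k = 6.53 × 10⁻⁴ s⁻¹)
    ring → over-reaction product (k = 3.68 × 10⁻⁵ s⁻¹)
    capture agent + activated form → trapped intermediate (k = 0.187 L mol⁻¹ s⁻¹)

At 30.0 min this flask holds 18.2% substrate and 73.8% of its capture agent, so the σ we read puts the split at 0.419: by that reckoning trapped intermediate is gaining faster than open dimer, while open dimer holds a lead of 6.3 points. A neighbour flask charged with 0.030 M of substrate starts at a split of 1.02, against 1.70 here, and ends with trapped intermediate ahead, 34.3% against 23.5% open dimer.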